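The cyclopentenone ring carbons C8–C12 and the exocyclic C7 of the target are taken to be the six ring carbons of a para-alkylphenol (C9 phenolic, C12 para), so the route rests on disconnecting C8–C9. One operation, a Lewis acid 1,2-acyl shift in an epoxy ketone, makes that bond, contracts a six-membered ring to the chlorocyclopentenone and expels C7 as a formyl group that enolises, ready for stereoretentive coupling. Its precursor is an enantiopure 2-chloro-4-silyloxy-4-[(Z)-oct-2-enyl]-5,6-epoxycyclohex-2-enone, made by dearomatising the phenol and differentiating the two enones of the quinol, with the epoxide set trans to the silyloxy group.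

Key step: step 9

Numbering: C1–C20 are the prostanoid positions of the target (C1 ester carbon, C8–C12 ring, C7 exocyclic, C13–C20 octenyl chain).

Assumption: the quinine-derived amine of step 5 is taken to select the enone that becomes C10=C11; if the first batch shows the opposite sense, its quinidine-derived pseudoenantiomer is used and nothing else changes.

Design remark: the epoxide of the rearrangement substrate is placed trans to the C12 silyloxy group, by silylating before the second epoxidation. In the cis arrangement C13 would lie antiperiplanar to the breaking C8–O bond and a pinacol-type shift from C12 would compete. The epoxide configuration itself is erased in step 9.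

Step 1
Reactants: 1 tyrosol
Product: 2 4-(2-bromoethyl)phenol
Conditions: 48% aq. HBr, 100 °C
Reagents that add atoms: hydrogen bromide, Br
Why: Protonation of the primary hydroxyl and SN2 displacement by bromide converts only the aliphatic alcohol, because the phenolic C–O bond cannot be substituted (acid-mediated alcohol-to-bromide exchange); no stereocentre is involved.

Step 2
Reactants: 2 4-(2-bromoethyl)phenol
Product: 3 [2-(4-hydroxyphenyl)ethyl]triphenylphosphonium bromide
Conditions: PPh3, toluene, 110 °C
Reagents that add atoms: triphenylphosphine, c1ccc(cc1)P(c1ccccc1)c1ccccc1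
Why: The unhindered primary bromide is displaced by the phosphine in an SN2 quaternisation, and without base the free phenol does not interfere.

Step 3
Reactants: 3 [2-(4-hydroxyphenyl)ethyl]triphenylphosphonium bromide; 4 hexanal
Product: 6 4-[(Z)-oct-2-enyl]phenol, via sodium phenolate ylide 5 (not isolated)
Conditions: NaN(SiMe3)2 (2.1 equiv), THF, 0 °C; then 4, −78 °C to rt; aq. NH4Cl
Reagents that add atoms: none
Why: Wittig reaction: the first equivalent of base forms the phenolate and the second the non-stabilised ylide, which adds to the aliphatic aldehyde under lithium-free conditions through the kinetically preferred cis-oxaphosphetane, so the new C14=C15 bond should be Z.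

Step 4
Reactants: 6 4-[(Z)-oct-2-enyl]phenol
Product: 7 4-hydroxy-4-[(Z)-oct-2-enyl]cyclohexa-2,5-dien-1-one
Conditions: PhI(OAc)2 (1.1 equiv), MeCN/H2O (3:1), 0 °C
Reagents that add atoms: water, O
Why: Oxidative dearomatisation: ligand exchange of the phenol at the trivalent iodine centre, loss of PhI and capture of the para carbon by water should give the cross-conjugated quinol (hypervalent iodine para-hydroxylation of a para-alkylphenol); the product is achiral, C12 being flanked by two enantiotopic enones.

Step 5
Reactants: 7 4-hydroxy-4-[(Z)-oct-2-enyl]cyclohexa-2,5-dien-1-one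
Product: 8 (4S,5R,6S)-5,6-epoxy-4-hydroxy-4-[(Z)-oct-2-enyl]cyclohex-2-en-1-one (epoxide cis to the hydroxyl)
Conditions: 9-amino-9-deoxy-epi-quinine (10 mol%), CF3CO2H (20 mol%), 50% aq. H2O2 (1.5 equiv), dioxane, 30 °C
Reagents that add atoms: hydrogen peroxide, OO
Why: Proposed new method: the primary amine salt condenses with the C9 carbonyl to a dienyl iminium ion, H2O2 adds to the beta carbon of one enone under guidance of the protonated quinuclidine, and the enamine so formed displaces water from the peroxide to close the epoxide; because the two enones are enantiotopic, the catalyst's facial preference combined with hydrogen-bond delivery syn to the C12 hydroxyl becomes a choice of enone (the future C10=C11), which fixes the later C12 configuration, and the minor trans diastereomer, which would sit mainly on the other enone, is to be removed by chromatography before step 6; closest known reaction types are the cinchona primary amine salt-catalysed epoxidation of cyclohex-2-enones with H2O2 and amine-salt-catalysed desymmetrising oxa-Michael additions to cyclohexadienones.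

Step 6
Reactants: 8 (4S,5R,6S)-5,6-epoxy-4-hydroxy-4-[(Z)-oct-2-enyl]cyclohex-2-en-1-one
Product: 10 (S)-2-chloro-4-hydroxy-4-[(Z)-oct-2-enyl]cyclohexa-2,5-dien-1-one, via trans-chlorohydrin 9 (not isolated)
Conditions: HCl (4 M in dioxane, 3 equiv), THF, 0 °C to rt
Reagents that add atoms: hydrogen chloride, Cl
Why: Chloride opens the protonated epoxide at C10, the carbon alpha to the carbonyl and remote from the neopentyl-like C11, and the chlorohydrin loses water across C10–C11 through its enol (known conversion of 2,3-epoxy ketones into 2-chloroenones with HCl); both epoxide stereocentres vanish and C12 becomes stereogenic solely because one of its two enone arms now carries chlorine.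

Step 7
Reactants: 10 (S)-2-chloro-4-hydroxy-4-[(Z)-oct-2-enyl]cyclohexa-2,5-dien-1-one
Product: 11 (S)-4-(tert-butyldimethylsilyloxy)-2-chloro-4-[(Z)-oct-2-enyl]cyclohexa-2,5-dien-1-one
Conditions: t-BuMe2SiOTf (1.3 equiv), 2,6-lutidine (2 equiv), CH2Cl2, −78 to 0 °C
Reagents that add atoms: tert-butyldimethylsilyl trifluoromethanesulfonate, CC(C)(C)[Si](C)(C)OS(=O)(=O)C(F)(F)F
Why: A silyl triflate with a hindered pyridine base silylates tertiary alcohols readily at low temperature, and doing so before the second epoxide exists avoids exposing an epoxide to the Lewis-acidic silylating agent.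

Step 8
Reactants: 11 (S)-4-(tert-butyldimethylsilyloxy)-2-chloro-4-[(Z)-oct-2-enyl]cyclohexa-2,5-dien-1-one
Product: 12 (4R,5R,6S)-4-(tert-butyldimethylsilyloxy)-2-chloro-5,6-epoxy-4-[(Z)-oct-2-enyl]cyclohex-2-en-1-one (epoxide trans to the silyloxy group)
Conditions: t-BuOOH (5.5 M in decane, 2 equiv), DBU (1.2 equiv), CH2Cl2, 0 °C
Reagents that add atoms: tert-butyl hydroperoxide, CC(C)(C)OO
Why: Weitz–Scheffer epoxidation: the peroxide anion should add to C8 of the unsubstituted enone (the 2-chloro enone is the poorer substrate for the addition–ring-closure sequence) from the face opposite to the C12–O bond, which is the best sigma acceptor and the site of electrostatic repulsion once the hydroxyl is capped, so the epoxide is expected trans to the silyloxy group; any cis isomer is to be removed by chromatography.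

Step 9
Reactants: 12 (4R,5R,6S)-4-(tert-butyldimethylsilyloxy)-2-chloro-5,6-epoxy-4-[(Z)-oct-2-enyl]cyclohex-2-en-1-one
Product: 13 (4R,5Z)-4-(tert-butyldimethylsilyloxy)-2-chloro-5-(hydroxymethylidene)-4-[(Z)-oct-2-enyl]cyclopent-2-en-1-one
Conditions: BF3·OEt2 (1.5 equiv), CH2Cl2, −40 to 0 °C; then aq. NaOAc
Reagents that add atoms: none
Why: BF3 activates the epoxide oxygen, the C8–O bond (the one beta to the carbonyl) lengthens and the C9 acyl carbon moves from C7 to C8 with its bonding pair, so C8–C9 is formed, the oxygen left on C7 becomes the aldehyde, and the resulting 2-formyl ketone tautomerises to the hydrogen-bonded Z hydroxymethylene form. The closest known reaction type is the Lewis acid isomerisation of 2,3-epoxycyclohexanones to 2-formylcyclopentanones, a Meinwald-type rearrangement with acyl as the migrating group. The cyclopentenone ring C8–C12 is closed by ring contraction through this 1,2-shift of a ring bond, not by a separate cyclisation. No new stereocentre is created, since C7 and C8 both become trigonal and C12 is untouched; the only new stereo-element, the Z enol, is held by the hydrogen bond to the C9 carbonyl. The step needs migration of C9 ahead of hydride from C7 and ahead of any group on C12: with the epoxide trans to the silyloxy group, C13 and the side-chain alkene are gauche to the breaking C8–O bond and cannot reach C8 from the rear, the only antiperiplanar C12 substituent is the oxygen buried under its silyl group, the donor that pushes the acyl shift is an anionic borate oxygen on C7 whereas C11 could be pushed only by a silyl ether, and acyl is the better migrating group than hydride in this reaction class.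

Step 10
Reactants: 13 (4R,5Z)-4-(tert-butyldimethylsilyloxy)-2-chloro-5-(hydroxymethylidene)-4-[(Z)-oct-2-enyl]cyclopent-2-en-1-one
Product: 15 (4R,5Z)-4-(tert-butyldimethylsilyloxy)-2-chloro-4-[(Z)-oct-2-enyl]-5-[(trifluoromethanesulfonyloxy)methylidene]cyclopent-2-en-1-one, via lithium enolate 14 (not isolated)
Conditions: LiN(SiMe3)2 (1.05 equiv), THF, −78 °C; then PhNTf2 (1.1 equiv), −78 to 0 °C
Reagents that add atoms: N-phenylbis(trifluoromethanesulfonimide), O=S(=O)(N(c1ccccc1)S(=O)(=O)C(F)(F)F)C(F)(F)F
Why: Enol triflate formation by O-sulfonylation of the 1,3-dicarbonyl enolate at the aldehyde-derived oxygen, where the lithium chelate between O7 and the C9 carbonyl should hold the C7=C8 bond Z and the E geometry is further disfavoured by the quaternary C12; triflation at the ring oxygen would create a cyclopentadiene and is not expected.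

Step 11
Reactants: 16 methyl hex-5-ynoate
Product: 17 methyl (E)-6-(4,4,5,5-tetramethyl-1,3,2-dioxaborolan-2-yl)hex-5-enoate
Conditions: pinacolborane (1.2 equiv), Cp2Zr(H)Cl (5 mol%), Et3N (10 mol%), neat, 60 °C
Reagents that add atoms: pinacolborane, [H]B1OC(C)(C)C(C)(C)O1
Why: Cp2Zr(H)Cl-catalysed syn hydroboration of the terminal alkyne places boron on the terminal carbon and gives the (E)-alkenylboronate, the ester being inert to pinacolborane.

Step 12
Reactants: 15 (4R,5Z)-4-(tert-butyldimethylsilyloxy)-2-chloro-4-[(Z)-oct-2-enyl]-5-[(trifluoromethanesulfonyloxy)methylidene]cyclopent-2-en-1-one; 17 methyl (E)-6-(4,4,5,5-tetramethyl-1,3,2-dioxaborolan-2-yl)hex-5-enoate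
Product: 18 methyl (5E,7Z,12R,14Z)-12-(tert-butyldimethylsilyloxy)-10-chloro-9-oxoprosta-5,7,10,14-tetraen-1-oate
Conditions: Pd(PPh3)4 (5 mol%), K3PO4 (3 equiv), dioxane/H2O (10:1), 25 °C, degassed
Reagents that add atoms: none
Why: Suzuki–Miyaura coupling: zerovalent palladium should insert into the C7–OTf bond of the electron-poor enol triflate much faster than into the C10–Cl bond, and transmetalation and reductive elimination proceed with retention at both alkenyl carbons, so the 7Z and 5E geometries are carried into the product with its new C6–C7 bond.

Step 13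
Reactants: 18 methyl (5E,7Z,12R,14Z)-12-(tert-butyldimethylsilyloxy)-10-chloro-9-oxoprosta-5,7,10,14-tetraen-1-oate
Product: 19 methyl (5E,7Z,12R,14Z)-10-chloro-12-hydroxy-9-oxoprosta-5,7,10,14-tetraen-1-oate (the target)
Conditions: HF·pyridine, pyridine, THF, 0 °C to rt
Reagents that add atoms: none
Why: Fluoride-assisted cleavage of the tertiary silyl ether under buffered, mildly acidic conditions (desilylation with HF·pyridine) should spare the base-sensitive cross-conjugated dienone, the methyl ester and the 7Z geometry; C12 is untouched.

Compound list (the spatial arrangement at C12 is that of the target from 8 onward; its descriptor changes only with substituent priorities)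

1 | tyrosol, 4-(2-hydroxyethyl)phenol | OCCc1ccc(O)cc1 | starting material
2 | 4-(2-bromoethyl)phenol | Oc1ccc(CCBr)cc1 | intermediate
3 | [2-(4-hydroxyphenyl)ethyl]triphenylphosphonium bromide | Oc1ccc(CC[P+](c2ccccc2)(c2ccccc2)c2ccccc2)cc1.[Br-] | intermediate
4 | hexanal | CCCCCC=O | starting material
5 | sodium 4-[2-(triphenylphosphoranylidene)ethyl]phenolate (ylide, not isolated) | [Na+].[O-]c1ccc(CC=P(c2ccccc2)(c2ccccc2)c2ccccc2)cc1 | intermediate
6 | 4-[(Z)-oct-2-enyl]phenol | CCCCC/C=C\Cc1ccc(O)cc1 | intermediate
7 | 4-hydroxy-4-[(Z)-oct-2-enyl]cyclohexa-2,5-dien-1-one (prochiral quinol) | CCCCC/C=C\CC1(O)C=CC(=O)C=C1 | intermediate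
8 | (4S,5R,6S)-5,6-epoxy-4-hydroxy-4-[(Z)-oct-2-enyl]cyclohex-2-en-1-one, epoxide cis to OH | CCCCC/C=C\C[C@]1(O)C=CC(=O)[C@H]2O[C@@H]12 | intermediate
9 | (2R,3S,4S)-2-chloro-3,4-dihydroxy-4-[(Z)-oct-2-enyl]cyclohex-5-en-1-one (trans-chlorohydrin, not isolated) | CCCCC/C=C\C[C@]1(O)C=CC(=O)[C@H](Cl)[C@H]1O | intermediate
10 | (S)-2-chloro-4-hydroxy-4-[(Z)-oct-2-enyl]cyclohexa-2,5-dien-1-one | CCCCC/C=C\C[C@@]1(O)C=C(Cl)C(=O)C=C1 | intermediate
11 | (S)-4-(tert-butyldimethylsilyloxy)-2-chloro-4-[(Z)-oct-2-enyl]cyclohexa-2,5-dien-1-one | CCCCC/C=C\C[C@@]1(O[Si](C)(C)C(C)(C)C)C=C(Cl)C(=O)C=C1 | intermediate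
12 | (4R,5R,6S)-4-(tert-butyldimethylsilyloxy)-2-chloro-5,6-epoxy-4-[(Z)-oct-2-enyl]cyclohex-2-en-1-one, epoxide trans to the silyloxy group | CCCCC/C=C\C[C@@]1(O[Si](C)(C)C(C)(C)C)C=C(Cl)C(=O)[C@H]2O[C@@H]12 | intermediate
13 | (4R,5Z)-4-(tert-butyldimethylsilyloxy)-2-chloro-5-(hydroxymethylidene)-4-[(Z)-oct-2-enyl]cyclopent-2-en-1-one | CCCCC/C=C\C[C@@]1(O[Si](C)(C)C(C)(C)C)C=C(Cl)C(=O)/C1=C\O | intermediate
14 | lithium enolate of 13 (Z, chelated, not isolated) | [Li+].CCCCC/C=C\C[C@@]1(O[Si](C)(C)C(C)(C)C)C=C(Cl)C(=O)/C1=C\[O-] | intermediate
15 | (4R,5Z)-4-(tert-butyldimethylsilyloxy)-2-chloro-4-[(Z)-oct-2-enyl]-5-[(trifluoromethanesulfonyloxy)methylidene]cyclopent-2-en-1-one | CCCCC/C=C\C[C@@]1(O[Si](C)(C)C(C)(C)C)C=C(Cl)C(=O)/C1=C\OS(=O)(=O)C(F)(F)F | intermediate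
16 | methyl hex-5-ynoate | COC(=O)CCCC#C | starting material
17 | methyl (E)-6-(4,4,5,5-tetramethyl-1,3,2-dioxaborolan-2-yl)hex-5-enoate | COC(=O)CCC/C=C/B1OC(C)(C)C(C)(C)O1 | intermediate
18 | methyl (5E,7Z,12R,14Z)-12-(tert-butyldimethylsilyloxy)-10-chloro-9-oxoprosta-5,7,10,14-tetraen-1-oate | CCCCC/C=C\C[C@@]1(O[Si](C)(C)C(C)(C)C)C=C(Cl)C(=O)/C1=C\C=C\CCCC(=O)OC | intermediate
19 | methyl (5E,7Z,12R,14Z)-10-chloro-12-hydroxy-9-oxoprosta-5,7,10,14-tetraen-1-oate | CCCCC/C=C\C[C@@]1(O)C=C(Cl)C(=O)/C1=C\C=C\CCCC(=O)OC | target

Total step count: 13. Longest linear sequence: 12 steps (steps 1–10, 12 and 13); step 11 is the single convergent step.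

Steps most likely to fail

Step 5, the one step outside established scope. The catalyst may discriminate poorly between the two enantiotopic enones, or its facial preference may oppose the hydroxyl-directed delivery so that both enones are epoxidised, and the mono-epoxide may be oxidised further to the bis-epoxide. The fallback uses known chemistry, sets out from 7 and comes back at 10. Hydroxyl-directed epoxidation of 7 with 30% H2O2 and catalytic NaOH in MeOH at 0 °C should give the cis-epoxy quinol as a racemate, that is 8 together with ent-8 F1. Treatment with HCl as in step 6 then leads, through 9 and ent-9 F2, to racemic chloroquinol, that is 10 together with ent-10 F3. Compound 10 is separated from its mirror image by preparative chromatography on a chiral stationary phase (amylose tris(3,5-dimethylphenylcarbamate)). This replaces asymmetric catalysis by resolution at the cost of half the material.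

Step 9. Hydride may shift from C7 to C8 and give the 1,2-diketone, fluoride may capture the opened epoxide, C11 may migrate from C12 under the push of the silyl ether oxygen, or the silyl group may be lost before the shift. The fallback sets out from 12 and comes back at 13 and makes no new compound (F0). Compound 12 is irradiated through Pyrex in degassed benzene, the known photochemical isomerisation of 2,3-epoxycyclohexanones to ring-contracted 1,3-dicarbonyl compounds. Homolysis of the C7–O bond leaves an oxygen radical on C8, the C8–C12 bond cleaves to a tertiary, allylic, oxygen-substituted radical, and recombination of C12 with C7 closes the five-membered ring. The former C7 is then the ring carbon and the former C8 the formyl carbon, which is the same compound 13. No cation is formed at C8, so neither hydride shift nor pinacol-type shift can intervene.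

Step 4. The doubly activated benzylic and allylic proton at C13 may be lost from the phenoxenium-type intermediate, which would lead to a quinone methide and its water adducts or oligomers in place of attack of water at the para carbon. The fallback sets out from 6 and comes back at 7. Singlet oxygen generated from 2KHSO5·KHSO4·K2SO4 and NaHCO3 in aqueous MeCN at rt should add across the phenolate ring to give 4-hydroperoxy-4-[(Z)-oct-2-enyl]cyclohexa-2,5-dien-1-one F4, which is reduced with Me2S to 7. This oxygenation involves no cation at the para position and is known for para-alkylphenols.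

Further compounds
F1 | step 5 | ent-8, (4R,5S,6R)-5,6-epoxy-4-hydroxy-4-[(Z)-oct-2-enyl]cyclohex-2-en-1-one | CCCCC/C=C\C[C@@]1(O)C=CC(=O)[C@@H]2O[C@H]12
F2 | step 5 | ent-9, (2S,3R,4R)-2-chloro-3,4-dihydroxy-4-[(Z)-oct-2-enyl]cyclohex-5-en-1-one (not isolated) | CCCCC/C=C\C[C@@]1(O)C=CC(=O)[C@@H](Cl)[C@@H]1O
F3 | step 5 | ent-10, (R)-2-chloro-4-hydroxy-4-[(Z)-oct-2-enyl]cyclohexa-2,5-dien-1-one | CCCCC/C=C\C[C@]1(O)C=C(Cl)C(=O)C=C1
F0 | step 9 | none | none
F4 | step 4 | 4-hydroperoxy-4-[(Z)-oct-2-enyl]cyclohexa-2,5-dien-1-one | CCCCC/C=C\CC1(OO)C=CC(=O)C=C1
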